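All runs stem from a simulated flask for an exercise.

Solvolysis product is the entry I have to reckon in this ledger of substrate, so I follow one substrate molecule through its forks.

| setting | elm | ash | cedar | grey | violet | ochre |
|---|---|---|---|---|---|---|
| substrate | 0.40 M | 0.40 M | 0.40 M | 0.40 M | 0.40 M | 0.40 M |
| second nucleophile | 0.73 equiv | 2.5 equiv | 5.7 equiv | 0.900 equiv | 2.20 equiv | 5.60 equiv |
| gas | 16 mM (held) | 16 mM (held) | 16 mM (held) | 16 mM (held) | 16 mM (held) | 16 mM (held) |
| remark | run made earlier | run made earlier | run made earlier |  |  |  |
| time |  |  |  | 25 h | 25 h | 25 h |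

| run | time / h | solvolysis product / % | target / % | other capture product / % | substrate / % |
|---|---|---|---|---|---|
| elm | 4.00 | 31.2 | 3.6 | 7.6 | 56.2 |
| elm | 8.00 | 50.3 | 5.6 | 10.3 | 32.3 |
| elm | 10.0 | 57.1 | 8.1 | 11.4 | 24.2 |
| elm | 15.0 | 66.2 | 8.9 | 11.5 | 11.6 |
| elm | 20.0 | 71.1 | 10.4 | 10.2 | 4.6 |
| ash | 1.50 | 10.0 | 0.9 | 7.5 | 79.5 |
| ash | 4.00 | 26.7 | 3.8 | 13.9 | 56.3 |
| ash | 8.00 | 43.5 | 7.0 | 16.5 | 30.9 |
| ash | 12.0 | 54.4 | 8.6 | 17.2 | 17.7 |
| ash | 20.0 | 63.7 | 9.7 | 19.5 | 5.7 |
| cedar | 4.00 | 22.6 | 3.5 | 16.6 | 56.5 |
| cedar | 8.00 | 40.9 | 5.4 | 21.7 | 31.7 |
| cedar | 10.0 | 47.0 | 7.2 | 21.8 | 23.9 |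
| cedar | 15.0 | 55.5 | 9.0 | 22.8 | 10.5 |
| cedar | 20.0 | 60.3 | 9.9 | 22.1 | 6.0 |

(each reading ± 0.5 percentage points)

- at the start none of the gas is in solution
- a reading of target is of its free form alone

- which of these there is most of at the end, counted by the substrate in it, grey (solvolysis product / other capture product / substrate / target)
- which of these there is most of at the end, counted by the substrate in it, violet (solvolysis product / other capture product / substrate / target)
- which of these there is most of at the end, counted by the substrate in it, ochre (solvolysis product / other capture product / substrate / target)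
- the largest of these amounts at the end, in percent of the substrate charged, grey
- the largest of these amounts at the end, in percent of the substrate charged, violet
- the largest of these amounts at the end, in percent of the substrate charged, ochre

The first entry is substrate left. At 4.00 h, the elm, ash and cedar runs read 56.2%, 56.3% and 56.5%, so c(substrate) reads the same across these loadings. The ash run gives a first-order constant of 0.142 /h, so I reckon 2.84% left at 25 h.

The second entry is other capture product. From 10.0 h to 20.0 h, the cedar run moves it by 0.3 percentage points, against a scatter of 0.5 points. Over the same interval, cedar gains 13 points of solvolysis product and loses 18 points of substrate. So cedar reads 0.743 as the late share: the fraction of substrate spent late that ends as solvolysis product. Target gains 2.7 points over that interval.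

The last entry closes the books. I take cedar's substrate on down to 2.84%, and by the late share that adds 2.3 points. Ochre's loading is close to cedar's, so I reckon 62.6% for ochre. Reading the last values between elm and ash on ln(loading) and adding the same gain, I reckon 72.2% for grey and 66.8% for violet. Solvolysis product is my pick for each: at 20.0 h cedar, the run with the least of it, reads 60.3% against 22.1% of other capture product.

The forecast picks solvolysis product, solvolysis product and solvolysis product for grey, violet and ochre, at 72.5%, 66.5% and 63%, with solvolysis product said to take “about 85% of the remaining substrate”.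

The flasks give solvolysis product, solvolysis product and solvolysis product, at 71.6%, 66.3% and 61.9%.

    gas ⇌ first nucleophile, rate k1*(csat - [first nucleophile]) (kL = 0.00810 /min)
    target ⇌ isomer of the product (K = 1.10, k = 2.80 × 10⁻⁴ /min)
    substrate → intermediate (k = 0.00240 /min)
    2 second nucleophile → homo dimer (k = 0.00590 /M/min)
    first nucleophile + intermediate → target (k = 2.40 /M/min)
    intermediate → solvolysis product (k = 0.100 /min)
    second nucleophile + intermediate → other capture product (k = 0.110 /M/min)

In ochre at 0.563 h, the half-life of intermediate by capture with second nucleophile was 0.090 h, shorter than the 0.12 h by solvolysis. At 25.0 h, with 2.3% of the charged second nucleophile left and homo dimer at 1.05 M, it was 2.1 h, longer than that. From 12.5 h to 25.0 h, ochre's late share is 0.732, against the 0.743 I read from cedar over an earlier interval. The pick in ochre turns at 6.93 h, where solvolysis product and substrate hold the same.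

The neighbour flask is ochre stopped at 10 h, where my constant gives 24.1% of substrate. Walking back from ochre's end with the late share gives 46.1% of solvolysis product. That flask holds 46.5%.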